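## Retrosynthetic overview
1. The chroman ring is formed last. The 6-chromanol comes from a 1-oxaspiro[4.5]decadienone by a 1,2-shift of the ring CH2 (five-membered spiro ether to six-membered chroman). The spirodienone comes from oxidative dearomatisation of a 4-alkyl-2,3,6-trimethylphenol that carries the (R)-tertiary alcohol, and the C2–O bond is never broken.
2. The aryl–C4 bond comes from a 4-lithiophenoxide and an (R)-2,2-disubstituted oxetane.
3. The oxetane comes from a C18 methyl ketone by catalytic asymmetric double methylene transfer (ketone to epoxide to oxetane), which sets C2.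
4. The C18 ketone comes from methyl vinyl ketone and a C14 Grignard reagent. The C14 unit comes from methallyl-MgCl and two molecules of (R)-1,4-dibromo-2-methylbutane, so C4' and C8' both come from one chiral C5 diol.
5. The arene comes from m-cresol and two MeOH, followed by para-bromination. Ring order: arene (bought), oxirane, oxetane, spiro-tetrahydrofuran, chroman.

Primed locants are side-chain carbons in tocopherol numbering. C8' is S by the CIP rules in the target because the isopropenyl end outranks the other chain. Its spatial arrangement is that of 8'R in α-tocopherol.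

Assumption: the (R)-BINOL-derived LaLi3 catalyst is taken to deliver CH2 to the Si face of the C18 methyl ketone; if its sense is the opposite, the mirror-image catalyst is used.

## Route

Step 1
Reactants: 1 (R)-2-methylbutane-1,4-diol
Product: 2 (R)-1,4-dibromo-2-methylbutane
Conditions: PPh3 (2.3 equiv), Br2 (2.3 equiv), MeCN/CH2Cl2, 0 °C → rt
Reagents that add atoms: bromine, BrBr
Why: Appel-type bromination with Ph3PBr2 replaces both primary hydroxyl groups by SN2 attack of bromide on the alkoxyphosphonium salts, so the C2 stereocentre, which is not a reaction site, is carried over unchanged and the hydride-shift by-products of hot HBr are avoided.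

Step 2
Reactants: 2 (R)-1,4-dibromo-2-methylbutane; 3 2-methylallylmagnesium chloride (0.5 M in THF)
Product: 4 (6R)-7-bromo-2,6-dimethylhept-1-ene
Conditions: 3 (1.2 equiv, slow addition), Li2CuCl4 (2 mol%), THF, −30 → 0 °C, run until 2 is consumed; distil
Reagents that add atoms: none
Why: Copper-catalysed Grignard–alkyl halide cross-coupling (Kochi type) is roughly ten times faster at the unbranched C4–Br than at the β-branched C1–Br, and since the wrong regioisomer keeps the fast bromide it is consumed by the small excess of 3 to an easily removed C13 diene, which leaves 4 isomerically clean with the stereocentre (later C8') untouched.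

Step 3
Reactants: 4 (6R)-7-bromo-2,6-dimethylhept-1-ene; 2 (R)-1,4-dibromo-2-methylbutane
Product: 6 (6S,10R)-11-bromo-2,6,10-trimethylundec-1-ene, via Grignard reagent 5 (not isolated)
Conditions: Mg, THF, 40 °C; then 2 (0.85 equiv), Li2CuCl4 (3 mol%), NMP (4 equiv), THF, 0 °C, run until 2 is consumed
Reagents that add atoms: none
Why: The same site-selective Kochi-type coupling, now with the bulkier β-branched Grignard reagent 5 and NMP as accelerator, joins C7' to the unhindered end of a second molecule of 2, so that both methyl stereocentres (C4' and C8') come from the one chiral C5 building block and neither is a reaction site.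

Step 4
Reactants: 6 (6S,10R)-11-bromo-2,6,10-trimethylundec-1-ene; 7 methyl vinyl ketone (but-3-en-2-one)
Product: 10 (6R,10S)-6,10,14-trimethylpentadec-14-en-2-one, via Grignard reagent 8 (not isolated), via silyl enol ether 9 (not isolated)
Conditions: Mg, THF, 40 °C; CuBr·SMe2 (10 mol%), DMPU (2 equiv), TMSCl (2 equiv), 7 (1.3 equiv), THF, −78 °C; then 1 M HCl, THF, 0 °C, 15 min
Reagents that add atoms: none
Why: TMSCl-accelerated copper-catalysed conjugate addition of a primary Grignard reagent to an enone traps the enolate as 9, which suppresses 1,2-addition and polymerisation of 7, and brief cold dilute acid hydrolyses 9 without touching the isopropenyl group or the stereocentres.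

Step 5
Reactants: 10 (6R,10S)-6,10,14-trimethylpentadec-14-en-2-one
Product: 12 (2R)-2-methyl-2-[(4R,8S)-4,8,12-trimethyltridec-12-en-1-yl]oxetane, via epoxide 11 (not isolated)
Conditions: Me2S(O)=CH2 (salt-free THF stock solution, 1.2 then 1.5 equiv), LaLi3[(R)-1,1'-binaphthalene-2,2'-diolate]3 (5 then 15 mol%), [2,4,6-(MeO)3C6H2]3P=O (5 then 15 mol%), MS 5 Å, THF, rt 12 h, then 45 °C 72 h
Reagents that add atoms: dimethyloxosulfonium methylide, C[S+](C)(=O)[CH2-]
Why: Catalytic asymmetric Corey–Chaykovsky epoxidation sets C2 (R) because the chiral lanthanum–lithium binaphtholate tells the methyl group from the long chain and steers CH2 to the Si face, and the second ylide equivalent opens 11 at its CH2 and recloses with loss of DMSO (epoxide-to-oxetane ring expansion, C2–O bond retained) faster for the matched epimer, which lifts the C2 purity to about 99:1.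

Step 6
Reactants: 13 m-cresol
Product: 14 2,3,6-trimethylphenol
Conditions: MeOH (6 equiv), H2O, vapour phase over a Fe2O3–Cr2O3–SiO2–K2O fixed bed, 350 °C; distil, crystallise
Reagents that add atoms: methanol, CO
Why: Ortho-selective vapour-phase C-methylation of phenols over iron oxide catalysts, the industrial process for this very phenol, works because the phenolate stands upright on the oxide surface and exposes only its two ortho positions to adsorbed methanol.

Step 7
Reactants: 14 2,3,6-trimethylphenol
Product: 15 4-bromo-2,3,6-trimethylphenol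
Conditions: NBS (1.0 equiv), MeCN, 0 °C
Reagents that add atoms: N-bromosuccinimide, O=C1CCC(=O)N1Br
Why: Electrophilic aromatic bromination goes to C4, the only free position para (or ortho) to the hydroxyl group, while the other free position is meta to it.

Step 8
Reactants: 15 4-bromo-2,3,6-trimethylphenol (2 equiv); 12 (2R)-2-methyl-2-[(4R,8S)-4,8,12-trimethyltridec-12-en-1-yl]oxetane
Product: 18 4-[(3R,7R,11S)-3-hydroxy-3,7,11,15-tetramethylhexadec-15-en-1-yl]-2,3,6-trimethylphenol, via lithium bromophenoxide 16 (not isolated), via dilithiated phenol 17 (not isolated)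
Conditions: n-BuLi (1 equiv per 15), THF, −78 °C; t-BuLi (2 equiv per 15), −78 °C; 12, then BF3·OEt2 dropwise, −78 → −30 °C; aq. NaHCO3
Reagents that add atoms: none
Why: Bromine–lithium exchange on the preformed lithium phenoxide gives a C-nucleophile that opens the BF3-activated oxetane by SN2 attack at its unsubstituted CH2 (Lewis-acid-assisted organolithium opening of oxetanes), so the aryl–C4 bond is made without a protecting group and the quaternary C2 centre, not being attacked, stays R.

Step 9
Reactants: 18 4-[(3R,7R,11S)-3-hydroxy-3,7,11,15-tetramethylhexadec-15-en-1-yl]-2,3,6-trimethylphenol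
Product: 20 (2R)-2,5,7,8-tetramethyl-2-[(4R,8S)-4,8,12-trimethyltridec-12-en-1-yl]-3,4-dihydro-2H-chromen-6-ol, via spirodienone 19 (not isolated)
Conditions: PhI(OAc)2 (1.0 equiv), (CF3)2CHOH/CH2Cl2, 0 °C, 15 min; evaporate with toluene; Me2AlCl (2.5 equiv), CH2Cl2 (0.02 M), −78 → −20 °C, Ar; aq. potassium sodium tartrate
Reagents that add atoms: none
Why: Proposed new method: PhI(OAc)2 dearomatises the phenol and the tertiary alcohol closes 5-exo on the para carbon (known oxidative spiroetherification) to give 19 as two spiro epimers, then Me2AlCl binds the dienone oxygen and the resulting aluminoxy-pentadienyl cation is quenched by a 1,2-shift of the ring CH2 from the spiro carbon to the only neighbouring CH position (carbon and not oxygen migrates because the cation left behind is an oxocarbenium ion), which expands the five-membered ether to the chroman, and the ring proton is lost to an Al–CH3 group as methane, so aromatisation is irreversible and no free Brønsted acid arises that could isomerise the isopropenyl group or ionise the tertiary C2–O bond (never broken, R retained, both spiro epimers converge); the closest known reaction types are the dienone–phenol and p-quinol-to-hydroquinone rearrangements, which have not been shown for a stereodefined tertiary spiro ether or under proton-scavenging organoaluminium conditions.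

## Compound list
1 | (R)-2-methylbutane-1,4-diol | OC[C@H](C)CCO | starting material
2 | (R)-1,4-dibromo-2-methylbutane | BrC[C@H](C)CCBr | intermediate
3 | 2-methylallylmagnesium chloride | C=C(C)C[Mg]Cl | starting material
4 | (6R)-7-bromo-2,6-dimethylhept-1-ene | C=C(C)CCC[C@@H](C)CBr | intermediate
5 | [(2R)-2,6-dimethylhept-6-en-1-yl]magnesium bromide | C=C(C)CCC[C@@H](C)C[Mg]Br | intermediate
6 | (6S,10R)-11-bromo-2,6,10-trimethylundec-1-ene | C=C(C)CCC[C@@H](C)CCC[C@@H](C)CBr | intermediate
7 | methyl vinyl ketone | C=CC(C)=O | starting material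
8 | [(2R,6S)-2,6,10-trimethylundec-10-en-1-yl]magnesium bromide | C=C(C)CCC[C@@H](C)CCC[C@@H](C)C[Mg]Br | intermediate
9 | trimethyl{[(6R,10S)-6,10,14-trimethylpentadeca-2,14-dien-2-yl]oxy}silane (E/Z mixture) | C=C(C)CCC[C@@H](C)CCC[C@@H](C)CCC=C(C)O[Si](C)(C)C | intermediate
10 | (6R,10S)-6,10,14-trimethylpentadec-14-en-2-one | C=C(C)CCC[C@@H](C)CCC[C@@H](C)CCCC(C)=O | intermediate
11 | (2R)-2-methyl-2-[(4R,8S)-4,8,12-trimethyltridec-12-en-1-yl]oxirane | C=C(C)CCC[C@@H](C)CCC[C@@H](C)CCC[C@]1(C)CO1 | intermediate
12 | (2R)-2-methyl-2-[(4R,8S)-4,8,12-trimethyltridec-12-en-1-yl]oxetane | C=C(C)CCC[C@@H](C)CCC[C@@H](C)CCC[C@]1(C)CCO1 | intermediate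
13 | m-cresol | Cc1cccc(O)c1 | starting material
14 | 2,3,6-trimethylphenol | Cc1ccc(C)c(C)c1O | intermediate
15 | 4-bromo-2,3,6-trimethylphenol | Cc1cc(Br)c(C)c(C)c1O | intermediate
16 | lithium 4-bromo-2,3,6-trimethylphenoxide | Cc1cc(Br)c(C)c(C)c1O[Li] | intermediate
17 | lithium 4-lithio-2,3,6-trimethylphenoxide | [Li]c1cc(C)c(O[Li])c(C)c1C | intermediate
18 | 4-[(3R,7R,11S)-3-hydroxy-3,7,11,15-tetramethylhexadec-15-en-1-yl]-2,3,6-trimethylphenol | C=C(C)CCC[C@@H](C)CCC[C@@H](C)CCC[C@@](C)(O)CCc1cc(C)c(O)c(C)c1C | intermediate
19 | (2R)-2,6,7,9-tetramethyl-2-[(4R,8S)-4,8,12-trimethyltridec-12-en-1-yl]-1-oxaspiro[4.5]deca-6,9-dien-8-one (both C5 epimers) | C=C(C)CCC[C@@H](C)CCC[C@@H](C)CCC[C@]1(C)CCC2(O1)C=C(C)C(=O)C(C)=C2C | intermediate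
20 | (2R)-2,5,7,8-tetramethyl-2-[(4R,8S)-4,8,12-trimethyltridec-12-en-1-yl]-3,4-dihydro-2H-chromen-6-ol | C=C(C)CCC[C@@H](C)CCC[C@@H](C)CCC[C@]1(C)CCc2c(C)c(O)c(C)c(C)c2O1 | target

## Step count and risks
Total step count: 9. Longest linear sequence: 7 (steps 1, 2, 3, 4, 5, 8, 9).

**Step 9, the new ring expansion.** The aluminium Lewis acid may ionise the tertiary C2–O bond of 19 or fail to trigger the shift. The oxidation may also leak to quinone methides.
- The fallback puts the second ring oxygen in place before the side chain is attached, so no skeletal shift is needed. It sets out from 15 and 12 and comes back to the route at 20.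
- Ullmann-type methoxylation of 15 (NaOMe, CuI, DMF/MeOH, 110 °C) gives 4-methoxy-2,3,6-trimethylphenol F1.
- Anhydrous bromination (Br2, CH2Cl2, −20 °C) fills the last free ring position to give 3-bromo-4-methoxy-2,5,6-trimethylphenol F2.
- n-BuLi then t-BuLi, as in step 8, give lithium 3-lithio-4-methoxy-2,5,6-trimethylphenoxide F3.
- BF3·OEt2-assisted opening of 12 gives 3-[(3R,7R,11S)-3-hydroxy-3,7,11,15-tetramethylhexadec-15-en-1-yl]-4-methoxy-2,5,6-trimethylphenol F4.
- PhI(OAc)2 in MeCN closes the tertiary alcohol onto the methoxy-bearing para carbon (known oxidative ketalisation of 4-alkoxyphenols). The product is the cyclic quinone monoketal (2R)-8a-methoxy-2,5,7,8-tetramethyl-2-[(4R,8S)-4,8,12-trimethyltridec-12-en-1-yl]-3,4-dihydro-2H-chromen-6(8aH)-one F5, a compound of the 8a-alkoxytocopherone type.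
- Ascorbic acid in aqueous THF/AcOH reduces F5 with loss of methanol to 20. The C2–O bond is again never broken.

**Step 8, the protecting-group-free aryllithium opening.** The poorly soluble dianion 17 may be consumed by BF3, or BF3 may open 12 at its tertiary carbon.
- The fallback reverses the polarity of the bond formation. It sets out from 12 and 15 and comes back at 18.
- Reductive lithiation of 12 with lithium 4,4'-di-tert-butylbiphenylide (THF, 0 °C) cleaves the less substituted C–O bond. This gives lithium (3S,7R,11S)-1-lithio-3,7,11,15-tetramethylhexadec-15-en-3-olate F6, with unchanged geometry at the carbinol carbon.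
- ZnCl2 converts F6 into lithium (3R,7R,11S)-1-(chlorozincio)-3,7,11,15-tetramethylhexadec-15-en-3-olate F7.
- Negishi coupling of F7 with 15 (Pd(OAc)2, SPhos, THF, 40 °C) gives 18 after aqueous work-up. The internal alkoxide takes up the phenol proton.

**Step 3 (and likewise step 2), the site selectivity between the two C–Br bonds of 2.** If the rate ratio is too small, regioisomeric bromides that cannot be separated are carried on.
- The fallback distinguishes the two ends by functional group instead of by rate. It sets out from 1 and 5 and comes back at 6.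
- Sulfonylation of 1 at the unhindered C4–OH with 2,4,6-triisopropylbenzenesulfonyl chloride (pyridine, −20 °C, regioisomer removed on silica) gives (3R)-4-hydroxy-3-methylbutyl 2,4,6-triisopropylbenzenesulfonate F8.
- Et3SiCl/imidazole gives (3R)-3-methyl-4-(triethylsilyloxy)butyl 2,4,6-triisopropylbenzenesulfonate F9.
- Li2CuCl4-catalysed coupling of F9 with 5 gives triethyl{[(2R,6S)-2,6,10-trimethylundec-10-en-1-yl]oxy}silane F10.
- Ph3PBr2 in CH2Cl2 converts the silyl ether F10 directly into 6.

## Further compounds
F1 | step 9 | 4-methoxy-2,3,6-trimethylphenol | COc1cc(C)c(O)c(C)c1C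
F2 | step 9 | 3-bromo-4-methoxy-2,5,6-trimethylphenol | COc1c(Br)c(C)c(O)c(C)c1C
F3 | step 9 | lithium 3-lithio-4-methoxy-2,5,6-trimethylphenoxide | COc1c([Li])c(C)c(O[Li])c(C)c1C
F4 | step 9 | 3-[(3R,7R,11S)-3-hydroxy-3,7,11,15-tetramethylhexadec-15-en-1-yl]-4-methoxy-2,5,6-trimethylphenol | C=C(C)CCC[C@@H](C)CCC[C@@H](C)CCC[C@@](C)(O)CCc1c(C)c(O)c(C)c(C)c1OC
F5 | step 9 | (2R)-8a-methoxy-2,5,7,8-tetramethyl-2-[(4R,8S)-4,8,12-trimethyltridec-12-en-1-yl]-3,4-dihydro-2H-chromen-6(8aH)-one (both C8a epimers) | C=C(C)CCC[C@@H](C)CCC[C@@H](C)CCC[C@]1(C)CCC2=C(C)C(=O)C(C)=C(C)C2(OC)O1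
F6 | step 8 | lithium (3S,7R,11S)-1-lithio-3,7,11,15-tetramethylhexadec-15-en-3-olate | C=C(C)CCC[C@@H](C)CCC[C@@H](C)CCC[C@@](C)(O[Li])CC[Li]
F7 | step 8 | lithium (3R,7R,11S)-1-(chlorozincio)-3,7,11,15-tetramethylhexadec-15-en-3-olate | C=C(C)CCC[C@@H](C)CCC[C@@H](C)CCC[C@@](C)(O[Li])CC[Zn]Cl
F8 | step 3 | (3R)-4-hydroxy-3-methylbutyl 2,4,6-triisopropylbenzenesulfonate | CC(C)c1cc(C(C)C)c(S(=O)(=O)OCC[C@@H](C)CO)c(C(C)C)c1
F9 | step 3 | (3R)-3-methyl-4-(triethylsilyloxy)butyl 2,4,6-triisopropylbenzenesulfonate | CC(C)c1cc(C(C)C)c(S(=O)(=O)OCC[C@@H](C)CO[Si](CC)(CC)CC)c(C(C)C)c1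
F10 | step 3 | triethyl{[(2R,6S)-2,6,10-trimethylundec-10-en-1-yl]oxy}silane | C=C(C)CCC[C@@H](C)CCC[C@@H](C)CO[Si](CC)(CC)CC
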